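**Retrosynthetic overview**
- The strategy rests on the trans diol at C1/C6 of the cyclohexane ring, where C1 is tertiary and carries the C7H2OBz arm: this is the anti-dihydroxylation pattern of a C1=C6 ring alkene.
- Target 17 comes from epoxide 15 (oxygen delivered by the C2 hydroxyl) by acid opening at C1 with inversion, assisted by the C7 benzoate; 15 comes from cyclohexene 14.
- The only ring is closed by ring-closing metathesis of acyclic diene 13 (1,1-disubstituted alkene at C1, vinyl group at C6), forming C1=C6.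
- Diene 13 comes from a Morita–Baylis–Hillman C1–C2 bond formation (aldehyde 7 + acrylate 8), which sets C2; C5 comes from kinetic resolution of hexa-1,5-dien-3-ol.

Key step: step 10

Remark on locants: C1 = ring carbon bearing the tertiary OH and the C7H2OBz arm; C2 = CHOH; C3, C4 = CH2; C5 = CHOBz; C6 = CHOH.
Remark: the C5 oxygen is carried as a benzoate that is deliberately cleaved in the hydride reduction of step 7 and put back, together with the C7 benzoate, in step 8.

Step 1
Reactants: 1 rac-hexa-1,5-dien-3-ol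
Product: 2 (3R)-hexa-1,5-dien-3-ol
Conditions: Ti(OiPr)4 (10 mol %), L-(+)-DIPT (15 mol %), t-BuOOH (0.6 equiv), 4 Å MS, CH2Cl2, −20 °C
Reagents that add atoms: none
Why: Sharpless kinetic resolution: with L-(+)-DIPT the allylic vinyl group of the (S)-alcohol should be epoxidised much faster (erythro-selective matched case), so that past half conversion the recovered alcohol should be the (R)-enantiomer that carries the future C5 configuration.

Step 2
Reactants: 2 (3R)-hexa-1,5-dien-3-ol; 3 benzoyl chloride
Product: 4 (3R)-hexa-1,5-dien-3-yl benzoate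
Conditions: pyridine, DMAP (cat.), CH2Cl2, 0 °C → rt
Reagents that add atoms: none
Why: DMAP-catalysed O-acylation gives a non-volatile, electron-withdrawing temporary ester on C5–O without touching the stereocentre.

Step 3
Reactants: 4 (3R)-hexa-1,5-dien-3-yl benzoate
Product: 6 (3R)-6-hydroxyhex-1-en-3-yl benzoate, via B-alkyl-9-BBN adduct 5 (not isolated)
Conditions: 9-BBN (1.1 equiv), THF, 0 °C → rt; then 30% H2O2, aq. NaOAc, 0 °C → rt
Reagents that add atoms: 9-borabicyclo[3.3.1]nonane, B1C2CCCC1CCC2 (boron stays in 5 only); hydrogen peroxide, OO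
Why: Chemoselective anti-Markovnikov hydroboration–oxidation: 9-BBN should add to the unhindered allyl terminus and spare the vinyl group, which is α-branched and deactivated by the allylic benzoate, and buffered peroxide oxidation spares the ester.

Step 4
Reactants: 6 (3R)-6-hydroxyhex-1-en-3-yl benzoate
Product: 7 (3R)-6-oxohex-1-en-3-yl benzoate
Conditions: TEMPO (10 mol %), PhI(OAc)2 (1.1 equiv), CH2Cl2, rt
Reagents that add atoms: none
Why: TEMPO/oxoammonium-catalysed oxidation should stop at the aldehyde and leave alkene and benzoate untouched.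

Step 5
Reactants: 7 (3R)-6-oxohex-1-en-3-yl benzoate; 8 1,1,1,3,3,3-hexafluoropropan-2-yl acrylate
Product: 9 1,1,1,3,3,3-hexafluoropropan-2-yl (3R,6R)-6-(benzoyloxy)-3-hydroxy-2-methylideneoct-7-enoate
Conditions: β-isocupreidine (10 mol %), DMF, −55 °C
Reagents that add atoms: none
Why: Asymmetric Morita–Baylis–Hillman reaction: conjugate addition of the quinuclidine nitrogen to the activated acrylate, aldol addition to the aldehyde and phenol-assisted proton transfer/elimination should form the C1–C2 bond and give the (R)-carbinol at C2 under catalyst control, the C5 centre being remote.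

Step 6
Reactants: 9 1,1,1,3,3,3-hexafluoropropan-2-yl (3R,6R)-6-(benzoyloxy)-3-hydroxy-2-methylideneoct-7-enoate
Product: 10 1,1,1,3,3,3-hexafluoropropan-2-yl (3R,6R)-6-(benzoyloxy)-3-[(tert-butyldimethylsilyl)oxy]-2-methylideneoct-7-enoate
Conditions: TBSOTf, 2,6-lutidine, CH2Cl2, −78 → 0 °C
Reagents that add atoms: tert-butyldimethylsilyl triflate, CC(C)(C)[Si](C)(C)OS(=O)(=O)C(F)(F)F
Why: Silyl triflate/lutidine silylation masks the hindered C2 hydroxyl under non-nucleophilic conditions (no retro-aldol or elimination), so that this oxygen alone stays unacylated later.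

Step 7
Reactants: 10 1,1,1,3,3,3-hexafluoropropan-2-yl (3R,6R)-6-(benzoyloxy)-3-[(tert-butyldimethylsilyl)oxy]-2-methylideneoct-7-enoate
Product: 11 (3R,6R)-3-[(tert-butyldimethylsilyl)oxy]-2-methylideneoct-7-ene-1,6-diol
Conditions: i-Bu2AlH (6 equiv), CH2Cl2, −78 → −20 °C; aq. KNaC4H4O6 work-up
Reagents that add atoms: none
Why: Hydride reduction: the activated acrylate ester is reduced by 1,2-addition to the primary allylic alcohol (C7) and the temporary C5 benzoate is cleaved in the same operation, while the silyl ether and both alkenes remain.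

Step 8
Reactants: 11 (3R,6R)-3-[(tert-butyldimethylsilyl)oxy]-2-methylideneoct-7-ene-1,6-diol; 3 benzoyl chloride (two equivalents are consumed, one per hydroxyl)
Product: 12 (3R,6R)-6-(benzoyloxy)-3-[(tert-butyldimethylsilyl)oxy]-2-methylideneoct-7-en-1-yl benzoate
Conditions: BzCl (2.5 equiv), pyridine, DMAP (cat.), CH2Cl2, 0 °C → rt
Reagents that add atoms: benzoyl chloride (the second equivalent, which supplies the second benzoyl group), O=C(Cl)c1ccccc1
Why: DMAP-catalysed double O-acylation: one molecule of benzoyl chloride esterifies the primary C7 hydroxyl and a second one the secondary C5 hydroxyl, which installs both benzoates of the target in one operation while C2–O is blocked as the silyl ether.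

Step 9
Reactants: 12 (3R,6R)-6-(benzoyloxy)-3-[(tert-butyldimethylsilyl)oxy]-2-methylideneoct-7-en-1-yl benzoate
Product: 13 (3R,6R)-6-(benzoyloxy)-3-hydroxy-2-methylideneoct-7-en-1-yl benzoate
Conditions: HF·pyridine, THF/pyridine, 0 °C → rt
Reagents that add atoms: none
Why: Fluoride-mediated desilylation under mildly acidic conditions frees the C2 hydroxyl and should not trigger the 1,3-benzoyl shift from C7–O to C2–O that a basic fluoride source could cause.

Step 10
Reactants: 13 (3R,6R)-6-(benzoyloxy)-3-hydroxy-2-methylideneoct-7-en-1-yl benzoate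
Product: 14 [(3R,6R)-3-(benzoyloxy)-6-hydroxycyclohex-1-en-1-yl]methyl benzoate
Conditions: second-generation Grubbs catalyst RuCl2(=CHPh)(PCy3)(H2IMes) (5 mol %), CH2Cl2 (5 mM), 40 °C
Reagents that add atoms: none
Why: Ring-closing olefin metathesis: the ruthenium benzylidene exchanges onto the unhindered C6 vinyl group by [2+2] cycloaddition/cycloreversion, the new alkylidene adds intramolecularly to the 1,1-disubstituted C1=CH2 alkene to give a ruthenacyclobutane, and cycloreversion forms C1=C6 and Ru=CH2, which leaves as ethylene. The closest known reaction type is RCM of Baylis–Hillman-derived 1,7-dienes (one terminal, one 1,1-disubstituted alkene) to 2-substituted cyclohex-2-en-1-ols. The six-membered carbocycle, the only ring of the target, is closed by this intramolecular alkylidene transfer, and no other ring size can compete. No stereocentre is formed, C2 and C5 are untouched, and the ring alkene can only be cis within the ring. The step needs cyclisation over cross-metathesis at the vinyl group and no alkene migration; high dilution, the bias for six-ring formation, loss of ethylene and the free allylic C2 hydroxyl, which speeds addition to the hindered alkene, should secure this.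

Step 11
Reactants: 14 [(3R,6R)-3-(benzoyloxy)-6-hydroxycyclohex-1-en-1-yl]methyl benzoate
Product: 15 [(1R,2R,5R,6S)-5-(benzoyloxy)-2-hydroxy-7-oxabicyclo[4.1.0]heptan-1-yl]methyl benzoate
Conditions: VO(acac)2 (5 mol %), t-BuOOH (1.5 equiv, decane), CH2Cl2, 0 °C → rt
Reagents that add atoms: tert-butyl hydroperoxide, CC(C)(C)OO
Why: Hydroxyl-directed epoxidation: the vanadium alkoxide of the allylic C2–OH delivers the peroxide oxygen to the face of C1=C6 syn to C2–OH, which is also the face opposite the C5 benzoate, so both new C–O bonds at C1 and C6 lie cis to C2–OH.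

Step 12
Reactants: 15 [(1R,2R,5R,6S)-5-(benzoyloxy)-2-hydroxy-7-oxabicyclo[4.1.0]heptan-1-yl]methyl benzoate
Product: 17 [(1S,2S,3R,6R)-3-(benzoyloxy)-1,2,6-trihydroxycyclohexyl]methyl benzoate (target), via spiro dioxolanylium ion 16 (not isolated)
Conditions: HClO4 (70% aq., 0.2 equiv), THF/H2O 4:1, 0 °C → rt
Reagents that add atoms: water, O
Why: Acid-catalysed epoxide hydrolysis with anchimeric assistance: the protonated epoxide should open at the tertiary, more cation-stabilising C1 by backside attack of the C7 benzoate carbonyl oxygen (five-membered acyloxonium ion 16), which inverts C1 while C6 keeps its oxygen; water then adds to the acyloxonium carbon and the orthoacid collapses to the tertiary C1–OH and the primary C7 benzoate, and direct anti attack of water at C1 leads to the same product.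

**Compound list**
1 | rac-hexa-1,5-dien-3-ol | C=CCC(O)C=C | starting material
2 | (3R)-hexa-1,5-dien-3-ol | C=CC[C@@H](O)C=C | intermediate
3 | benzoyl chloride | O=C(Cl)c1ccccc1 | starting material
4 | (3R)-hexa-1,5-dien-3-yl benzoate | C=CC[C@@H](OC(=O)c1ccccc1)C=C | intermediate
5 | (3R)-6-(9-borabicyclo[3.3.1]nonan-9-yl)hex-1-en-3-yl benzoate | C=C[C@H](OC(=O)c1ccccc1)CCCB1C2CCCC1CCC2 | intermediate (not isolated)
6 | (3R)-6-hydroxyhex-1-en-3-yl benzoate | C=C[C@H](OC(=O)c1ccccc1)CCCO | intermediate
7 | (3R)-6-oxohex-1-en-3-yl benzoate | C=C[C@H](OC(=O)c1ccccc1)CCC=O | intermediate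
8 | 1,1,1,3,3,3-hexafluoropropan-2-yl acrylate | C=CC(=O)OC(C(F)(F)F)C(F)(F)F | starting material
9 | 1,1,1,3,3,3-hexafluoropropan-2-yl (3R,6R)-6-(benzoyloxy)-3-hydroxy-2-methylideneoct-7-enoate | C=C(C(=O)OC(C(F)(F)F)C(F)(F)F)[C@H](O)CC[C@@H](OC(=O)c1ccccc1)C=C | intermediate
10 | 1,1,1,3,3,3-hexafluoropropan-2-yl (3R,6R)-6-(benzoyloxy)-3-[(tert-butyldimethylsilyl)oxy]-2-methylideneoct-7-enoate | C=C(C(=O)OC(C(F)(F)F)C(F)(F)F)[C@H](O[Si](C)(C)C(C)(C)C)CC[C@@H](OC(=O)c1ccccc1)C=C | intermediate
11 | (3R,6R)-3-[(tert-butyldimethylsilyl)oxy]-2-methylideneoct-7-ene-1,6-diol | C=C(CO)[C@H](O[Si](C)(C)C(C)(C)C)CC[C@@H](O)C=C | intermediate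
12 | (3R,6R)-6-(benzoyloxy)-3-[(tert-butyldimethylsilyl)oxy]-2-methylideneoct-7-en-1-yl benzoate | C=C(COC(=O)c1ccccc1)[C@H](O[Si](C)(C)C(C)(C)C)CC[C@@H](OC(=O)c1ccccc1)C=C | intermediate
13 | (3R,6R)-6-(benzoyloxy)-3-hydroxy-2-methylideneoct-7-en-1-yl benzoate (metathesis precursor) | C=C(COC(=O)c1ccccc1)[C@H](O)CC[C@@H](OC(=O)c1ccccc1)C=C | intermediate
14 | [(3R,6R)-3-(benzoyloxy)-6-hydroxycyclohex-1-en-1-yl]methyl benzoate (metathesis product) | O=C(OCC1=C[C@H](OC(=O)c2ccccc2)CC[C@H]1O)c1ccccc1 | intermediate
15 | [(1R,2R,5R,6S)-5-(benzoyloxy)-2-hydroxy-7-oxabicyclo[4.1.0]heptan-1-yl]methyl benzoate (epoxide oxygen cis to C2–OH, trans to C5–OBz) | O=C(OC[C@]12O[C@H]1[C@H](OC(=O)c1ccccc1)CC[C@H]2O)c1ccccc1 | intermediate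
16 | spiro 2-phenyl-1,3-dioxolan-2-ylium perchlorate spanning C1–O and C7–O, C1–O bond on the face opposite the C6 hydroxyl, C2–OH and C6–OH free, C5 benzoate | O[C@H]1[C@H](OC(=O)c2ccccc2)CC[C@@H](O)[C@@]13COC(c2ccccc2)=[O+]3.[O-]Cl(=O)(=O)=O | intermediate (not isolated)
17 | [(1S,2S,3R,6R)-3-(benzoyloxy)-1,2,6-trihydroxycyclohexyl]methyl benzoate (route locants: 1S,2R,5R,6S) | O=C(OC[C@]1(O)[C@H](O)CC[C@@H](OC(=O)c2ccccc2)[C@@H]1O)c1ccccc1 | target

**Step count and risk**
Total steps: 12. Longest linear sequence: 12 steps (from 1).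

Steps most likely to fail:

Step 12. The epoxide may open at C6 instead of C1 through participation of the C5 benzoate (anti to the epoxide oxygen), which would invert C6; the benzoyl groups may also redistribute when the orthoacid collapses. The fallback sets out from 12 and comes back at 17; it builds the trans C1/C6 diol by osmylation and an oxidation–reduction at C6 instead of an epoxide opening. RCM of silyl ether 12 under the conditions of step 10 should give [(3R,6R)-3-(benzoyloxy)-6-[(tert-butyldimethylsilyl)oxy]cyclohex-1-en-1-yl]methyl benzoate F1. OsO4 (cat.)/NMO in acetone–water should dihydroxylate anti to the bulky allylic silyl ether that flanks the fully substituted alkene carbon, to give the cis C1/C6 diol with both new hydroxyls on the face of the C5 benzoate F2. Dess–Martin periodinane should oxidise only the secondary C6 hydroxyl, giving the C6 ketone with the tertiary C1 hydroxyl retained F3. Me4NBH(OAc)3 in MeCN/AcOH, bound to the tertiary C1–OH, should deliver hydride to the same face of the carbonyl and give the C2 silyl ether of the target F4. HF·pyridine then gives 17.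

Step 5. Conversion of the unbranched aliphatic aldehyde may be slow, the adduct may be lost to dioxanone formation with a second aldehyde molecule, or catalyst control may be incomplete. The fallback sets out from 7 and comes back at 13; it makes the C1–C2 bond without stereocontrol and sets C2 by reagent-controlled ketone reduction. 2-Bromoprop-2-en-1-ol is silylated (TBSCl, imidazole) to tert-butyl[(2-bromoprop-2-en-1-yl)oxy]dimethylsilane F5. Nozaki–Hiyama–Kishi coupling of F5 with 7 (CrCl2, NiCl2 cat., DMF) should give (3R)-7-{[(tert-butyldimethylsilyl)oxy]methyl}-6-hydroxyocta-1,7-dien-3-yl benzoate as both carbinol epimers F6. Dess–Martin oxidation gives the enone (3R)-7-{[(tert-butyldimethylsilyl)oxy]methyl}-6-oxoocta-1,7-dien-3-yl benzoate F7. Corey–Bakshi–Shibata reduction with the (S)-2-methyl-oxazaborolidine and catecholborane (branched alkenyl group as the large substituent) should give the (3R,6R)-carbinol F8. Bu4NF removes the primary silyl ether to give (3R,6R)-6-hydroxy-7-(hydroxymethyl)octa-1,7-dien-3-yl benzoate F9, and BzCl/2,4,6-collidine at −78 °C should acylate the primary hydroxyl selectively to give 13.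

Step 10. The catalyst may stall after initiation (dimerisation through the vinyl group without engagement of the hindered 1,1-disubstituted alkene), or ruthenium hydride species may cause alkene migration or redox isomerisation of the free allylic alcohol. The fallback sets out from 10 and comes back at 14; it moves ring closure to the acrylate stage, where no free hydroxyl is present, and reduces afterwards. RCM of 10 (second-generation Hoveyda–Grubbs catalyst RuCl2(=CH-C6H4-2-OiPr)(H2IMes), toluene, 80 °C) should give 1,1,1,3,3,3-hexafluoropropan-2-yl (3R,6R)-3-(benzoyloxy)-6-[(tert-butyldimethylsilyl)oxy]cyclohex-1-ene-1-carboxylate F10. i-Bu2AlH reduces the ester and cleaves the benzoate to (1R,4R)-4-[(tert-butyldimethylsilyl)oxy]-3-(hydroxymethyl)cyclohex-2-en-1-ol F11. BzCl (two equivalents)/pyridine/DMAP gives the silyl-protected cyclohexene dibenzoate F1 described above, and HF·pyridine gives 14.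

**Further compounds**
F1 | step 12 | [(3R,6R)-3-(benzoyloxy)-6-[(tert-butyldimethylsilyl)oxy]cyclohex-1-en-1-yl]methyl benzoate | O=C(OCC1=C[C@H](OC(=O)c2ccccc2)CC[C@H]1O[Si](C)(C)C(C)(C)C)c1ccccc1
F2 | step 12 | cis C1/C6 diol, both hydroxyls on the face of the C5 benzoate, C2 silyl ether, C5 and C7 benzoates | O=C(OC[C@]1(O)[C@H](O[Si](C)(C)C(C)(C)C)CC[C@@H](OC(=O)c2ccccc2)[C@H]1O)c1ccccc1
F3 | step 12 | C6 ketone with tertiary C1 hydroxyl, C2 silyl ether, C5 and C7 benzoates | O=C(OC[C@]1(O)[C@H](O[Si](C)(C)C(C)(C)C)CC[C@@H](OC(=O)c2ccccc2)C1=O)c1ccccc1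
F4 | step 12 | C2 tert-butyldimethylsilyl ether of target 17 | O=C(OC[C@]1(O)[C@H](O[Si](C)(C)C(C)(C)C)CC[C@@H](OC(=O)c2ccccc2)[C@@H]1O)c1ccccc1
F5 | step 5 | tert-butyl[(2-bromoprop-2-en-1-yl)oxy]dimethylsilane | C=C(Br)CO[Si](C)(C)C(C)(C)C
F6 | step 5 | (3R)-7-{[(tert-butyldimethylsilyl)oxy]methyl}-6-hydroxyocta-1,7-dien-3-yl benzoate, both C6 epimers | C=C(CO[Si](C)(C)C(C)(C)C)C(O)CC[C@@H](OC(=O)c1ccccc1)C=C
F7 | step 5 | (3R)-7-{[(tert-butyldimethylsilyl)oxy]methyl}-6-oxoocta-1,7-dien-3-yl benzoate | C=C(CO[Si](C)(C)C(C)(C)C)C(=O)CC[C@@H](OC(=O)c1ccccc1)C=C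
F8 | step 5 | (3R,6R)-7-{[(tert-butyldimethylsilyl)oxy]methyl}-6-hydroxyocta-1,7-dien-3-yl benzoate | C=C(CO[Si](C)(C)C(C)(C)C)[C@H](O)CC[C@@H](OC(=O)c1ccccc1)C=C
F9 | step 5 | (3R,6R)-6-hydroxy-7-(hydroxymethyl)octa-1,7-dien-3-yl benzoate | C=C(CO)[C@H](O)CC[C@@H](OC(=O)c1ccccc1)C=C
F10 | step 10 | 1,1,1,3,3,3-hexafluoropropan-2-yl (3R,6R)-3-(benzoyloxy)-6-[(tert-butyldimethylsilyl)oxy]cyclohex-1-ene-1-carboxylate | O=C(OC(C(F)(F)F)C(F)(F)F)C1=C[C@H](OC(=O)c2ccccc2)CC[C@H]1O[Si](C)(C)C(C)(C)C
F11 | step 10 | (1R,4R)-4-[(tert-butyldimethylsilyl)oxy]-3-(hydroxymethyl)cyclohex-2-en-1-ol | OCC1=C[C@H](O)CC[C@H]1O[Si](C)(C)C(C)(C)C
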